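**Numbering.** Briarane numbering, read along the target SMILES: C16=C5, C4=C3, C2 (butyrate), C1 (methyl C15), C14=C13, C12 (OAc), C11 (methyl C20, OH), C10, C9 (OAc), C8 (OH), C17 (methyl C18), C19 (lactone C=O), ring O, C7, C6 (Cl). β is the face of ring A that carries C15 and α is the other face. The SMILES decodes as 1S,2S,3Z,6S,7R,8R,9S,10S,11S,12R,17R.

**Assumption.** Compounds 1, 2, 5, 17 (as a THF solution) and 24 are taken as commercial. The antipode of each chiral ligand (steps 2 and 16) is the one matched to the configuration drawn.

## The problem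

- **Ring system.** The skeleton is a bicyclo[8.4.0]tetradecane. Cyclohexene ring A (C1, C10–C14) is trans-fused through quaternary C1 and methine C10 to the ten-membered ring B (C1–C10). Ring B carries the γ-lactone ring C (C7, C8, C17, C19, O) in trans fusion.
- **Hardest feature.** Ring B is the main difficulty, because a ten-membered ring resists end-to-end closure. This one also holds a Z C3=C4 bond conjugated with the C5=C16 exomethylene, five stereocentres (C2, C6, C7, C8, C9) and two fully substituted carbons (C1, C8).
- **Stereocentres that can control each other.** C1, C2, C9, C10, C11 and C12 can do so on a rigid carbocycle. O2, O9, C15 and C20 lie on one face; H-10, 11-OH and 12-OAc lie on the other, the last two forming a cis-diol.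
- **Remote stereocentres.** C6, C7, C8 and C17 lie across the ring and are related mainly to one another. Cl-6/O-7 is the anti adduct of an E C6=C7 olefin, O-7/O-8 are anti, and C17 is epimerisable.
- **Fragile groups.** These are the secondary allylic chloride (SN2′, elimination), the β-hydroxy lactone (retro-aldol, dehydration) and two free tertiary alcohols. In addition, the butyrate at O2 must be told apart from the acetates at O9 and O12.
- **Enabling feature.** The atoms O–C8–C7–C6–C5(=C16)–C4=C3 are the retron of an oxy-Cope rearrangement whose accepting π bond is an allene. Reconnecting C3 to C8 shrinks ring B to a six-membered ring D (C1, C2, C3, C8, C9, C10). The result is a trans-decalin whose substitution (O at C2, C8 and C9, methyl at C1) is that of an alkoxy-toluquinone.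

## Retrosynthesis

**31 ⇒ 27 (acyl C–O bonds).**
- The three esters are removed first because none would survive carbanion chemistry.
- O2 carries a TES group. O9 (TBS) and O11/O12 (acetonide) carry groups that fall together.
- Butyrate goes on alone (28 → 29) and both acetates go on in one operation (30 → 31).
- The forward steps need only secondary-over-tertiary acylation selectivity.

**27 ⇒ 25 ⇒ 23 + 24 (C6–Cl, O7–C19, C8–C17).**
- The Cl-6/O-7 anti pair is traced to the trans epoxide of 25. Chloride opens it at the allylic C6 and the freed 7-OH lactonises.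
- Cutting C8–C17 as an aldol bond leaves ketone 23 and ethyl propanoate 24.
- A cut at C7–C8 or C8–C9 would break ring B again, and halolactonisation of a C6=C7 olefin has the wrong electronic bias.
- The precursor loses ring C and three stereocentres.
- The forward steps require addition to a hindered ketone under control by the adjacent epoxide.

**23 ⇒ 22 ⇒ 21 (epoxide O, C6–C7 unsaturation).**
- Epoxide 23 comes from E-enone 22.
- Enone 22 comes from silyl enol ether 21, whose double bond position (C7=C8) is a free gift of the key step.
- Two more stereocentres disappear.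
- The forward epoxidation must be face-selective on a flexible ring, so it is placed under catalyst control.

**21 ⇒ 18 (cut C5–C6, reconnect C3–C8; key step).**
- Among all ring B bonds, C5–C6 is the one whose cleavage is compensated by a [3,3] shift.
- That shift turns the diene into an allenyl group on C3 and turns C6–C7 into a vinyl group on C8.
- Cuts at C3=C4 or C2–C3 only give long open chains.
- Precursor 18 is a trans-decalin with no medium ring and no olefin geometry to set.
- The forward reaction must give Z at C3=C4 and must not fragment.

**18 ⇒ 16 + 17 and 16 ⇒ 15 (C7–C8, C3–C4).**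
- The vinyl group is added to ketone 16.
- The α-allenyl ketone is the product of a propargyl vinyl ether Claisen rearrangement of 15.
- This choice places C4, C5 and C16 on the ring oxygen of C8 from the start and fixes the regiochemistry at C3 rather than C9, which enolate chemistry could not guarantee.

**15 ⇒ 13 ⇒ 11 ⇒ 7 (C–O and C–H bonds on the decalin).**
- O2 and O9 are carbonyl groups reduced one after the other from the face opposite C15. Sequential reduction also differentiates them.
- The cis 11,12-diol with the C13=C14 bond is the mono-dihydroxylation product of ring A diene 11.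
- Diene 11 is made from the cyclohexene of 7 by bromination and double dehydrobromination.
- All six stereocentres follow from the angular methyl group.

**7 ⇒ 6 ⇒ 4 + 5 and 4 ⇒ 1 + 2 (C1–C14, C10–C11, C8–O).**
- Ring A is cut by a retro-Diels–Alder reaction into piperylene 5 and propargyloxy-toluquinone 4.
- C10 is epimerisable next to C9=O, so the trans fusion is reachable.
- Quinone 4 comes from toluquinone 1 and propargyl alcohol 2.
- Five bought compounds (1, 2, 5, 17, 24) supply all twenty skeletal carbons.

## Roads not taken

**Alternative 1:** The most obvious plan.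
- Cut: ring B at C3=C4 (or at C2–C3), with the ring closed last.
- Forward key step: ring-closing metathesis of the fully functionalised seco-tetraene A1 with second-generation Grubbs catalyst, or a CrCl2/NiCl2-mediated closure at C2–C3.
- Why the chosen plan is better:
  - All ten stereocentres would have to be built on a ring A fragment with two long arms before the ring exists.
  - The closure fights the strain and entropy of a ten-membered ring.
  - Z geometry is not assured, and the 1,3-diene offers the catalyst a second initiation site that leads to ring-contracted products.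
  - The allylic chloride must either survive the metal or be added afterwards on an unbiased ring.
  - The chosen plan never closes a medium ring end to end and obtains the Z geometry from a locked chair.

**Alternative 2:**
- Cut: reconnect C4 to C9, which gives a cis-fused hydrophenanthrene.
- Forward key step: open it late by Wharton–Grob fragmentation of 1,3-hydroxy mesylate A2, giving C9 ketone A3 with the Z C3=C4 bond.
- Point in its favour: stereocontrol on rigid six-membered rings is attractive.
- Why the chosen plan is better:
  - A2 is pentacyclic and has more stereocentres than the target, including an equatorial mesylate and a cis ring fusion that serve only the fragmentation.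
  - A3 is an α-ketol prone to acyloin shift and retro-aldol cleavage under the basic conditions.
  - C9 must still be reduced and C6 chlorinated.
  - The precursor is more complex than the product, which is the opposite of what a key step should offer.

**Alternative 3:**
- Cut: the biomimetic cut at C1–C10, which leads to the 14-membered macrocyclic triene A4.
- Forward key step: a transannular disrotatory 6π electrocyclisation that closes ring A and ring B together and gives the ring A diene needed for dihydroxylation.
- Why the chosen plan is better: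
  - The required trans relation of C2 and C9 forces C2 into the inside position of a fully substituted triene terminus.
  - Such trienes cyclise slowly and prefer 1,7-hydrogen shifts from the neighbouring methyl groups.
  - Nothing in A4 controls the sense of rotation relative to C2 and C9.
  - The macrocycle itself needs a long stereocontrolled open-chain synthesis.
  - The chosen plan reaches the same ring A diene (11) by a Diels–Alder reaction and two simple operations.

Key step: step 14

## Route

Step 1
Reactants: 1 2-methyl-1,4-benzoquinone (2 equiv); 2 prop-2-yn-1-ol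
Product: 4 2-methyl-5-(prop-2-yn-1-yloxy)-1,4-benzoquinone, via alkoxyhydroquinone 3 (not isolated)
Conditions: ZnCl2 (cat.), 2 as solvent, rt to 40 °C
Reagents that add atoms: none
Why: Lewis-acid-catalysed conjugate addition of an alcohol to a quinone followed by redox exchange (oxidative alkoxylation, the classical entry to 2-alkoxy-5-methylquinones); the alcohol adds at the free position least deactivated by the methyl donor, and the electron-rich hydroquinone 3 is reoxidised by the second equivalent of 1.

Step 2
Reactants: 4 2-methyl-5-(prop-2-yn-1-yloxy)-1,4-benzoquinone; 5 (E)-penta-1,3-diene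
Product: 6 cis-fused endo adduct 4a,8-dimethyl-2-(prop-2-yn-1-yloxy)-4a,5,8,8a-tetrahydronaphthalene-1,4-dione (C15 β; H-10 β; C20 α)
Conditions: TiCl2(OiPr)2 (20 mol %), TADDOL (22 mol %, the enantiomer that leads to the 1S series), 4 Å MS, toluene/CH2Cl2, −78 to −30 °C
Reagents that add atoms: none
Why: Asymmetric Lewis-acid-catalysed Diels–Alder reaction in which the propargyloxy oxygen and the neighbouring C9 carbonyl chelate titanium; this leaves C1=C10 as the only dienophile (C3=C8 is a deactivated vinylogous ester), makes C1 the more electrophilic end so that it bonds to the unsubstituted diene terminus C14, and lets the TADDOLate shield one face to set C1 as 1S. Suprafacial endo addition makes C15 and H-10 cis and places C20 cis to C9.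

Step 3
Reactants: 6 cis-fused adduct
Product: 7 trans-fused isomer of 6 (H-10 α; C15 β; C20 α equatorial)
Conditions: DBU (0.2 equiv), THF, 0 °C to rt
Reagents that add atoms: none
Why: Base-catalysed epimerisation through the C9 enolate, C10 being the only enolisable stereocentre; the trans-fused form with equatorial C20 is taken as the thermodynamic product, as in classical quinone-adduct chemistry, while C1 and C11 are untouched.

Step 4
Reactants: 7 trans-fused enedione
Product: 8 diaxial 12α,13β-dibromide of 7
Conditions: Br2 (1.0 equiv), CH2Cl2, −78 °C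
Reagents that add atoms: bromine, BrBr
Why: Electrophilic anti addition to the only nucleophilic π bond (C3=C8 lies between two carbonyl groups and the propargylic alkyne is far slower); a bromonium ion on the open α face and Fürst–Plattner opening give the diaxial dibromide.

Step 5
Reactants: 8 dibromo enedione
Product: 9 9β-alcohol (axial OH; C2 vinylogous ester retained)
Conditions: NaBH4, CeCl3·7H2O, MeOH/CH2Cl2, −78 °C
Reagents that add atoms: none
Why: Luche 1,2-reduction; the C9 carbonyl is outside the push-pull system and is much more electrophilic than the vinylogous ester carbonyl C2. The axial C15 closes the β face, so hydride arrives from α and gives the 9β-alcohol, the sense seen with 6-oxo steroids.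

Step 6
Reactants: 9 9β-alcohol
Product: 10 9β-tert-butyldimethylsilyl ether of 9
Conditions: TBSOTf, 2,6-lutidine, CH2Cl2, −40 to 0 °C
Reagents that add atoms: tert-butyldimethylsilyl triflate, CC(C)(C)[Si](C)(C)OS(=O)(=O)C(F)(F)F
Why: Silylation of a hindered secondary alcohol with a silyl triflate; no stereocentre is touched and O9 is now marked differently from O2.

Step 7
Reactants: 10 dibromide
Product: 11 ring A 11,13-diene (C11(C20)=C12–C13=C14; H-10 α)
Conditions: DBU (5 equiv), toluene, 100 °C
Reagents that add atoms: none
Why: Twofold E2 dehydrobromination; 12α-Br is antiperiplanar to H-11β and 13β-Br to H-14α, and no antiperiplanar hydrogen exists for vinyl bromide formation. With C9 already reduced, H-10 is no longer acidic and the diene cannot slip into conjugation.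

Step 8
Reactants: 11 ring A diene
Product: 12 11α,12α-diol (C20 β; C13=C14 retained)
Conditions: OsO4 (2 mol %), NMO (1.05 equiv), acetone/H2O, 0 °C
Reagents that add atoms: osmium tetroxide, O=[Os](=O)(=O)=O; N-methylmorpholine N-oxide, C[N+]1([O-])CCOCC1; water, O
Why: Upjohn dihydroxylation; the trisubstituted, most electron-rich C11=C12 bond reacts before the neopentyl C13=C14 bond, the push-pull C3=C8 bond and the alkyne. C15 and the 9β-silyloxy group close the β face, so syn addition from α sets C11 and C12 together.

Step 9
Reactants: 12 diol
Product: 13 11α,12α-acetonide of 12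
Conditions: 2-methoxypropene, PPTS (cat.), CH2Cl2, 0 °C
Reagents that add atoms: 2-methoxypropene, COC(C)=C
Why: Acetonide formation on a cis-diol under mild acid; the low temperature and the small amount of alcohol released keep the vinylogous ester from exchanging its propargyloxy group.

Step 10
Reactants: 13 vinylogous ester
Product: 14 2β-alcohol (equatorial OH; C3=C8 propargyl enol ether retained)
Conditions: iBu2AlH, CH2Cl2, −78 °C; aqueous potassium sodium tartrate work-up
Reagents that add atoms: none
Why: 1,2-Reduction of a vinylogous ester (first half of a Stork–Danheiser sequence, stopped before any acid); hydride attacks axially from the α face, anti to C15, and gives the equatorial 2β-alcohol, and the non-acidic work-up keeps the enol ether.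

Step 11
Reactants: 14 2β-alcohol
Product: 15 2β-triethylsilyl ether of 14
Conditions: TESOTf, 2,6-lutidine, CH2Cl2, −78 °C
Reagents that add atoms: triethylsilyl triflate, CC[Si](CC)(CC)OS(=O)(=O)C(F)(F)F
Why: Buffered silylation that avoids ionisation of the allylic enol ether alcohol; TES on O2 and TBS on O9 can later be removed in that order.

Step 12
Reactants: 15 propargyl enol ether
Product: 16 3α-(propa-1,2-dienyl) 8-ketone (allenyl equatorial; 2β-OTES; 9β-OTBS)
Conditions: toluene, BHT (trace), base-washed sealed tube, 135 °C
Reagents that add atoms: none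
Why: Propargyl vinyl ether Claisen rearrangement (Saucy–Marbet type) that forms C3–C4 and turns O–CH2–C≡CH into CH=C=CH2; it is regiospecific because the enol ether position was fixed in step 1. The β face of C3 is 1,3-diaxial to C15, so the bond forms on the α face and gives the equatorial, also thermodynamic, allenyl group, and neutral conditions avoid prototropic shift.

Step 13
Reactants: 16 allenyl ketone; 17 vinylmagnesium bromide
Product: 18 8α-vinyl-8β-ol (axial vinyl cis to the equatorial 3α-allenyl group)
Conditions: LaCl3·2LiCl (0.3 equiv), THF, −78 °C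
Reagents that add atoms: none
Why: Lanthanide-assisted Grignard 1,2-addition, which suppresses enolisation at the acidic C3–H; attack antiperiplanar to the axial C9–O bond (polar Felkin–Anh) and away from the silyloxy group and C15 is axial attack from the α face, which sets C8.

Step 14
Reactants: 18 8α-vinyl-8β-ol
Product: 21 (3Z)-bicyclo[8.4.0] 8-trimethylsilyl enol ether (C7=C8; C3=C4–C5(=C16) diene), via potassium alkoxide 19 (not isolated), via potassium enolate 20 (not isolated)
Conditions: KH, 18-crown-6, THF, 0 °C to rt; then TMSCl, Et3N, −78 °C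
Reagents that add atoms: chlorotrimethylsilane, C[Si](C)(C)Cl
Why: KH/18-crown-6 gives the naked alkoxide 19, whose charge weakens C3–C8 and triggers an anionic oxy-Cope [3,3] shift through the six centres C6=C7–C8–C3–C4=C5; the closest known reactions are the anionic oxy-Cope four-carbon enlargement of 1,2-dialkenylcyclohexanols to cyclodecenones and the Cope rearrangement of 1,2,6-trienes, where an allene accepts the new bond at its central carbon. Ring B is closed by ring enlargement and not end to end: C5–C6 forms while C3–C8 breaks, so six-membered ring D becomes the ten-membered ring without the entropy cost of a macrocyclisation. Because the new bond ends at the allene centre C5, the remaining cumulated bond emerges as the C5=C16 exomethylene conjugated with the new C3=C4 bond, which is the complete diene of the target. No stereocentre is created: C3 and C8 are erased and C1, C2, C9, C10, C11 and C12 are spectators. The selectivity needed is Z at C3=C4; in the locked trans-decalin the axial vinyl and equatorial allenyl groups are gauche, and in the only accessible chair array C2 is axial on C3 (hence Z) while C9 is equatorial on C8 (in-ring E enolate). The 8-epimer or a boat array would give E, so the facial selectivity of step 13 and the rigidity of the decalin secure the geometry. Enolate formation, the change from allene to conjugated diene and the release of the three syn-axial β groups (C15, O9, C20) drive the reaction. Enolate 20 is regiodefined at C7=C8, and its capture as 21 allows C6 and C7 to be functionalised next.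

Step 15
Reactants: 21 silyl enol ether
Product: 22 (3Z,6E)-3,5(16),6-trien-8-one
Conditions: Pd(OAc)2 (1.05 equiv), MeCN, rt
Reagents that add atoms: none
Why: Saegusa–Ito oxidation; divalent palladium replaces silicon at C7 and syn β-hydride elimination of a C6 hydrogen, from the conformer with C5 anti to C8, should give the E enone. The position of the new double bond is dictated by the enol ether from step 14.

Step 16
Reactants: 22 trienone
Product: 23 (6R,7S)-trans-6,7-epoxy 8-ketone
Conditions: La(OiPr)3, (R)-BINOL, Ph3As=O (10 mol % each), tBuOOH (decane), 4 Å MS, THF, rt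
Reagents that add atoms: tert-butyl hydroperoxide, CC(C)(C)OO
Why: Catalytic asymmetric nucleophilic epoxidation of an E enone (Weitz–Scheffer type); peroxide adds to C6 and ring closure at C7 keeps the E geometry as a trans epoxide. The chiral lanthanum complex, not the flexible ring, chooses the face (the (R)-BINOL series is associated with αS,βR epoxy ketones, here 7S,6R), and the electron-rich olefins are not touched by a nucleophilic oxidant.

Step 17
Reactants: 23 epoxy ketone; 24 ethyl propanoate
Product: 25 aldol adduct (tertiary 8-OH anti to the epoxide oxygen at C7; C17 as in the target; ethyl ester)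
Conditions: LiN(iPr)2, 24, THF, −78 °C; then 23, −78 °C; AcOH quench at −78 °C
Reagents that add atoms: none
Why: Lithium ester enolate aldol addition to a ketone; a lithium chelate between C8=O and the epoxide oxygen exposes the carbonyl face flanked by H-7, which gives O8 anti to O7 and sets C8, and the cold acid quench prevents retro-aldol. C17 arises from the closed Zimmerman–Traxler array and stays correctable, since in the lactone the 17-methyl group trans to C9 is the thermodynamic arrangement.

Step 18
Reactants: 25 epoxy alcohol ester
Product: 27 6-chloro 7,19-lactone (6S; 8-OH free; 2-OTES; 9-OTBS; 11,12-acetonide), via chlorohydrin ester 26 (not isolated)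
Conditions: TiCl2(OiPr)2 (1.5 equiv), CH2Cl2, −20 to 0 °C; aqueous work-up; then PPTS (cat.), toluene, 45 °C
Reagents that add atoms: dichlorotitanium diisopropoxide, CC(C)O[Ti](Cl)(Cl)OC(C)C
Why: Titanium-assisted halide opening of a 2,3-epoxy alcohol at its C-3 position, here C6, which is also the allylic carbon; chelation of 8-OH and the epoxide oxygen delivers chloride to C6 with inversion, so the trans epoxide gives the anti Cl-6/O-7 pair of the target. The freed 7-OH closes the γ-lactone by 5-exo-trig acyl substitution on the ethyl ester, and the tertiary 8-OH cannot compete because it would form a β-lactone.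

Step 19
Reactants: 27 chloro lactone
Product: 28 2-alcohol (TES removed)
Conditions: HF·pyridine, pyridine, THF, 0 °C
Reagents that add atoms: none
Why: Buffered fluoride cleaves the triethylsilyl ether well before the hindered TBS ether; the acetonide, lactone and allylic chloride tolerate these nearly neutral conditions.

Step 20
Reactants: 28 2-alcohol
Product: 29 2-butanoate
Conditions: (PrCO)2O, Et3N, DMAP (cat.), CH2Cl2, 0 °C to rt
Reagents that add atoms: butanoic anhydride, CCCC(=O)OC(=O)CCC
Why: DMAP-catalysed acylation; O2 is the only free secondary hydroxyl group, and the tertiary 8-OH is much slower.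

Step 21
Reactants: 29 2-butanoate
Product: 30 8,9,11,12-tetraol (TBS and acetonide removed)
Conditions: 48 % aq. HF, MeCN, 0 °C to rt
Reagents that add atoms: none
Why: Aqueous HF removes the silyl ether and hydrolyses the acetonide in one operation; the medium is non-basic, which protects the chloride, the butanoate and the β-hydroxy lactone.

Step 22
Reactants: 30 tetraol
Product: 31 target CNP0114781.2
Conditions: Ac2O, pyridine, DMAP (cat.), rt
Reagents that add atoms: acetic anhydride, CC(=O)OC(C)=O
Why: Selective acetylation of the two secondary alcohols O9 and O12 in the presence of the tertiary alcohols at C8 and C11; no stereocentre is touched.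

## Compound list

1 | 2-methyl-1,4-benzoquinone | CC1=CC(=O)C=CC1=O | starting material
2 | prop-2-yn-1-ol | C#CCO | starting material
3 | 2-methyl-5-(prop-2-yn-1-yloxy)benzene-1,4-diol | Cc1cc(O)c(OCC#C)cc1O | intermediate
4 | 2-methyl-5-(prop-2-yn-1-yloxy)-1,4-benzoquinone | CC1=CC(=O)C(OCC#C)=CC1=O | intermediate
5 | (E)-penta-1,3-diene | C/C=C/C=C | starting material
6 | cis-fused endo Diels–Alder adduct (C15 β, H-10 β, C20 α) | C#CCOC1=CC(=O)[C@@]2(C)CC=C[C@@H](C)[C@H]2C1=O | intermediate
7 | trans-fused enedione (H-10 α) | C#CCOC1=CC(=O)[C@@]2(C)CC=C[C@@H](C)[C@@H]2C1=O | intermediate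
8 | 12α,13β-dibromo enedione | C#CCOC1=CC(=O)[C@@]2(C)C[C@H](Br)[C@@H](Br)[C@@H](C)[C@@H]2C1=O | intermediate
9 | 9β-alcohol | C#CCOC1=CC(=O)[C@@]2(C)C[C@H](Br)[C@@H](Br)[C@@H](C)[C@@H]2[C@@H]1O | intermediate
10 | 9β-OTBS dibromide | C#CCOC1=CC(=O)[C@@]2(C)C[C@H](Br)[C@@H](Br)[C@@H](C)[C@@H]2[C@@H]1O[Si](C)(C)C(C)(C)C | intermediate
11 | ring A 11,13-diene | C#CCOC1=CC(=O)[C@@]2(C)C=CC=C(C)[C@@H]2[C@@H]1O[Si](C)(C)C(C)(C)C | intermediate
12 | 11α,12α-diol | C#CCOC1=CC(=O)[C@@]2(C)C=C[C@@H](O)[C@@](C)(O)[C@@H]2[C@@H]1O[Si](C)(C)C(C)(C)C | intermediate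
13 | 11α,12α-acetonide | C#CCOC1=CC(=O)[C@@]2(C)C=C[C@H]3OC(C)(C)O[C@@]3(C)[C@@H]2[C@@H]1O[Si](C)(C)C(C)(C)C | intermediate
14 | 2β-alcohol, propargyl enol ether | C#CCOC1=C[C@H](O)[C@@]2(C)C=C[C@H]3OC(C)(C)O[C@@]3(C)[C@@H]2[C@@H]1O[Si](C)(C)C(C)(C)C | intermediate
15 | 2β-OTES propargyl enol ether | C#CCOC1=C[C@H](O[Si](CC)(CC)CC)[C@@]2(C)C=C[C@H]3OC(C)(C)O[C@@]3(C)[C@@H]2[C@@H]1O[Si](C)(C)C(C)(C)C | intermediate
16 | 3α-allenyl 8-ketone | C=C=C[C@H]1[C@H](O[Si](CC)(CC)CC)[C@@]2(C)C=C[C@H]3OC(C)(C)O[C@@]3(C)[C@@H]2[C@H](O[Si](C)(C)C(C)(C)C)C1=O | intermediate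
17 | vinylmagnesium bromide | C=C[Mg]Br | starting material
18 | 3α-allenyl-8α-vinyl-8β-ol | C=C=C[C@H]1[C@H](O[Si](CC)(CC)CC)[C@@]2(C)C=C[C@H]3OC(C)(C)O[C@@]3(C)[C@@H]2[C@H](O[Si](C)(C)C(C)(C)C)[C@@]1(O)C=C | intermediate
19 | potassium alkoxide of 18 | [K+].C=C=C[C@H]1[C@H](O[Si](CC)(CC)CC)[C@@]2(C)C=C[C@H]3OC(C)(C)O[C@@]3(C)[C@@H]2[C@H](O[Si](C)(C)C(C)(C)C)[C@@]1([O-])C=C | intermediate
20 | ring-enlarged potassium enolate (C7=C8) | [K+].[O-]/C1=C\CC(=C)/C=C\[C@H](O[Si](CC)(CC)CC)[C@@]2(C)C=C[C@H]3OC(C)(C)O[C@@]3(C)[C@@H]2[C@@H]1O[Si](C)(C)C(C)(C)C | intermediate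
21 | (3Z)-8-trimethylsilyl enol ether | C[Si](C)(C)O/C1=C\CC(=C)/C=C\[C@H](O[Si](CC)(CC)CC)[C@@]2(C)C=C[C@H]3OC(C)(C)O[C@@]3(C)[C@@H]2[C@@H]1O[Si](C)(C)C(C)(C)C | intermediate
22 | (3Z,6E)-3,5(16),6-trien-8-one | O=C1/C=C/C(=C)/C=C\[C@H](O[Si](CC)(CC)CC)[C@@]2(C)C=C[C@H]3OC(C)(C)O[C@@]3(C)[C@@H]2[C@@H]1O[Si](C)(C)C(C)(C)C | intermediate
23 | (6R,7S)-trans-epoxy ketone | C=C1/C=C\[C@H](O[Si](CC)(CC)CC)[C@@]2(C)C=C[C@H]3OC(C)(C)O[C@@]3(C)[C@@H]2[C@H](O[Si](C)(C)C(C)(C)C)C(=O)[C@H]4O[C@@H]41 | intermediate
24 | ethyl propanoate | CCC(=O)OCC | starting material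
25 | aldol adduct (epoxy alcohol ester) | C=C1/C=C\[C@H](O[Si](CC)(CC)CC)[C@@]2(C)C=C[C@H]3OC(C)(C)O[C@@]3(C)[C@@H]2[C@H](O[Si](C)(C)C(C)(C)C)[C@](O)([C@@H](C)C(=O)OCC)[C@H]4O[C@@H]41 | intermediate
26 | 6-chloro-7,8-diol ester | C=C1/C=C\[C@H](O[Si](CC)(CC)CC)[C@@]2(C)C=C[C@H]3OC(C)(C)O[C@@]3(C)[C@@H]2[C@H](O[Si](C)(C)C(C)(C)C)[C@](O)([C@@H](C)C(=O)OCC)[C@@H](O)[C@H]1Cl | intermediate
27 | protected 6-chloro lactone | C=C1/C=C\[C@H](O[Si](CC)(CC)CC)[C@@]2(C)C=C[C@H]3OC(C)(C)O[C@@]3(C)[C@@H]2[C@H](O[Si](C)(C)C(C)(C)C)[C@]2(O)[C@@H](C)C(=O)O[C@H]2[C@H]1Cl | intermediate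
28 | 2-alcohol | C=C1/C=C\[C@H](O)[C@@]2(C)C=C[C@H]3OC(C)(C)O[C@@]3(C)[C@@H]2[C@H](O[Si](C)(C)C(C)(C)C)[C@]2(O)[C@@H](C)C(=O)O[C@H]2[C@H]1Cl | intermediate
29 | 2-butanoate | C=C1/C=C\[C@H](OC(=O)CCC)[C@@]2(C)C=C[C@H]3OC(C)(C)O[C@@]3(C)[C@@H]2[C@H](O[Si](C)(C)C(C)(C)C)[C@]2(O)[C@@H](C)C(=O)O[C@H]2[C@H]1Cl | intermediate
30 | 2-butanoate 8,9,11,12-tetraol | C=C1/C=C\[C@H](OC(=O)CCC)[C@@]2(C)C=C[C@@H](O)[C@@](C)(O)[C@@H]2[C@H](O)[C@]2(O)[C@@H](C)C(=O)O[C@H]2[C@H]1Cl | intermediate
31 | CNP0114781.2 | C=C1/C=C\[C@H](OC(=O)CCC)[C@@]2(C)C=C[C@@H](OC(C)=O)[C@@](C)(O)[C@@H]2[C@H](OC(C)=O)[C@]2(O)[C@@H](C)C(=O)O[C@H]2[C@H]1Cl | target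

## Step count and least certain steps

Total step count: 22. Longest linear sequence: 22 steps, from 1. The other building blocks 2, 5, 17 and 24 enter unchanged.

**Step 14 (key step).**
- Most likely failures are processes open to the free alkoxide:
  - heterolytic cleavage of C3–C8 to an allenyl/propargyl anion that is protonated or recombines without geometric control;
  - addition of the alkoxide oxygen to the allene;
  - base-induced isomerisation of the allene;
  - migration of silicon from O9 to O8, which removes the charge acceleration;
  - leakage through a boat array, which would erode the Z geometry.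
- Fallback: set out from 18 and silylate it (TMSOTf, 2,6-lutidine) to the trimethylsilyl ether F1. Run the rearrangement as a neutral thermal silyloxy-Cope reaction (o-dichlorobenzene, about 190 °C, base-washed glass).
- No anion is present in this variant, and its direct product is silyl enol ether 21, where the route is rejoined.

**Step 2.**
- Facial discrimination may be poor.
- Regiocontrol may be lost if titanium binds only the more basic C2 carbonyl instead of chelating.
- Fallback:
  - Set out from 4 and 5 with SnCl4, a chelating achiral promoter, in the racemic series, and run steps 3 to 8 unchanged.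
  - Resolve at the diol stage by esterifying the accessible 12-OH with (S)-O-methylmandelic acid (DCC, DMAP). This gives the mandelate F2 and, from the antipode, the diastereomeric mandelate F3.
  - Separate the two by chromatography. Saponification of F2 (LiOH, THF/H2O, 0 °C) comes back to the route at 12.

**Step 12.**
- At the temperature of the rearrangement, the β-allenyl ketone may undergo prototropic isomerisation to a conjugated dienone.
- The enol ether may also lose silanol before it rearranges.
- Fallback:
  - Set out from 15 and hydrolyse the enol ether (oxalic acid on wet silica gel, CH2Cl2, 0 °C) to the 8-ketone F4.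
  - Form its kinetic C3 enolate (LiN(iPr)2, −78 °C) and add propynal to give the propargylic aldol F5. The carbinol epimers are of no consequence.
  - Apply the Myers allene synthesis (2-nitrobenzenesulfonylhydrazide, PPh3, DEAD, −15 °C to rt). This converts the propargylic alcohol into the terminal allene and comes back at 16.

**Step 17.**
- The hindered ketone may be enolised toward C9.
- The adduct may revert by retro-aldol reaction.
- The carbonyl face may not be controlled by the chelate.
- Fallback:
  - Set out from 23 and use lithium prop-1-yn-1-olate F6 (from ethyl 2,2-dibromopropanoate and tBuLi). This is a small, weakly basic nucleophile that adds irreversibly.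
  - It closes to a β-lactone enolate, and protonation gives the spiro β-lactone F7.
  - Opening of the epoxide of F7 with anhydrous HCl in Et2O frees the 7-OH, which attacks the strained β-lactone carbonyl. This acyl shift liberates the 8-OH and comes back at 27.

**Step 18.**
- Chloride may attack C16 with allylic transposition.
- C6 may partly ionise, with loss of inversion.
- The epoxide may migrate toward C8 (Payne type) before it is opened.
- Fallback:
  - Change the order of events. Set out from 23, where the carbonyl group disfavours ionisation and no free 8-OH is present.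
  - Open the epoxide with LiCl/AcOH in THF to the chloro ketol F8, then acylate the 7-OH with 2-bromopropanoyl bromide (pyridine, −40 °C) to the bromo ester F9.
  - Close ring C by an intramolecular Reformatsky reaction (activated Zn, THF, or Et2Zn with catalytic RhCl(PPh3)3). This forms C8–C17 under tether control and comes back at 27.

## Further compounds

F1 | step 14 | 8-O-trimethylsilyl ether of 18 | C=C=C[C@H]1[C@H](O[Si](CC)(CC)CC)[C@@]2(C)C=C[C@H]3OC(C)(C)O[C@@]3(C)[C@@H]2[C@H](O[Si](C)(C)C(C)(C)C)[C@@]1(O[Si](C)(C)C)C=C
F2 | step 2 | 12-O-[(S)-O-methylmandelate] of 12 | C#CCOC1=CC(=O)[C@@]2(C)C=C[C@@H](OC(=O)[C@@H](OC)c3ccccc3)[C@@](C)(O)[C@@H]2[C@@H]1O[Si](C)(C)C(C)(C)C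
F3 | step 2 | 12-O-[(S)-O-methylmandelate] of the antipode of 12 | C#CCOC1=CC(=O)[C@]2(C)C=C[C@H](OC(=O)[C@@H](OC)c3ccccc3)[C@](C)(O)[C@H]2[C@H]1O[Si](C)(C)C(C)(C)C
F4 | step 12 | 8-ketone with unsubstituted C3 | O=C1C[C@H](O[Si](CC)(CC)CC)[C@@]2(C)C=C[C@H]3OC(C)(C)O[C@@]3(C)[C@@H]2[C@@H]1O[Si](C)(C)C(C)(C)C
F5 | step 12 | 3α-(1-hydroxyprop-2-ynyl) 8-ketone (carbinol epimers) | C#CC(O)[C@H]1[C@H](O[Si](CC)(CC)CC)[C@@]2(C)C=C[C@H]3OC(C)(C)O[C@@]3(C)[C@@H]2[C@H](O[Si](C)(C)C(C)(C)C)C1=O
F6 | step 17 | lithium prop-1-yn-1-olate | [Li+].CC#C[O-]
F7 | step 17 | spiro β-lactone at C8 with 6,7-epoxide | C=C1/C=C\[C@H](O[Si](CC)(CC)CC)[C@@]2(C)C=C[C@H]3OC(C)(C)O[C@@]3(C)[C@@H]2[C@H](O[Si](C)(C)C(C)(C)C)[C@@]5(OC(=O)[C@@H]5C)[C@H]4O[C@@H]41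
F8 | step 18 | 6-chloro-7-hydroxy 8-ketone | C=C1/C=C\[C@H](O[Si](CC)(CC)CC)[C@@]2(C)C=C[C@H]3OC(C)(C)O[C@@]3(C)[C@@H]2[C@H](O[Si](C)(C)C(C)(C)C)C(=O)[C@@H](O)[C@H]1Cl
F9 | step 18 | 7-O-(2-bromopropanoyl) derivative of F8 | C=C1/C=C\[C@H](O[Si](CC)(CC)CC)[C@@]2(C)C=C[C@H]3OC(C)(C)O[C@@]3(C)[C@@H]2[C@H](O[Si](C)(C)C(C)(C)C)C(=O)[C@@H](OC(=O)C(C)Br)[C@H]1Cl
A1 | alternative 1 | 3,4-seco-tetraene for ring-closing metathesis | C=CC(=C)[C@H](Cl)[C@@H]1OC(=O)[C@H](C)[C@@]1(O)[C@@H](OC(C)=O)[C@H]1[C@](C)(O)[C@H](OC(C)=O)C=C[C@]1(C)[C@@H](OC(=O)CCC)C=C
A2 | alternative 2 | cis-fused hydrophenanthrene 9-hydroxy 3-mesylate (C4–C9 bond present) | C=C1C[C@@H]2OC(=O)[C@H](C)[C@@]2(O)[C@@]3(O)[C@@H]1[C@@H](OS(C)(=O)=O)[C@H](O[Si](CC)(CC)CC)[C@@]4(C)C=C[C@H]5OC(C)(C)O[C@@]5(C)[C@H]34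
A3 | alternative 2 | fragmentation product, (3Z)-9-ketone | C=C1/C=C\[C@H](O[Si](CC)(CC)CC)[C@@]2(C)C=C[C@H]3OC(C)(C)O[C@@]3(C)[C@@H]2C(=O)[C@]2(O)[C@@H](C)C(=O)O[C@H]2C1
A4 | alternative 3 | 14-membered macrocyclic 1(14),10,12-triene | C=C1/C=C\[C@H](OC(=O)CCC)/C(C)=C\C=C/C(C)=C/[C@H](OC(C)=O)[C@]2(O)[C@@H](C)C(=O)O[C@H]2[C@H]1Cl
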